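## Retrosynthetic overview

1. The (3S)-isoflavan comes from an (S)-3-aryl-6-hydroxy-7,8-dimethoxy-3,4-dihydrocoumarin by reduction of the C2 carbonyl to CH2 and O-debenzylation.
2. The dihydrocoumarin comes from a one-flask [3+3] union that forms C4–C4a and then O1–C2. The β-carbon of a 2-arylacrolein is made nucleophilic as a chiral carbene-bound homoenolate and attacks the electrophilic C5 of 2,3-dimethoxy-1,4-benzoquinone. C3 is set by catalyst-controlled protonation in the same flask.
3. The 2-arylacrolein comes from 2'-hydroxy-3',4'-dimethoxyacetophenone (benzylation, Wittig, SeO2). The quinone comes from 2,3-dimethoxyphenol (O2, Co(salen)).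
4. Ring order: ring B is bought. Ring A enters as the quinone and is aromatised in the key step, which also closes ring C (the pyran). No ring is made afterwards.

Assumption: the facial sense of the protonation in step 5 cannot be predicted with certainty. Both antipodes of the catalyst are equally available; the one that gives the S lactone is to be established on the first run (chiral HPLC, CD comparison with known 3S isoflavans).

## Route

**Step 1**
Reactants: 1 2,3-dimethoxyphenol
Product: 2 2,3-dimethoxy-1,4-benzoquinone
Conditions: O2 (1 atm), Co(salen) (5 mol %), DMF, rt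
Reagents that add atoms: dioxygen, O=O
Why: Salcomine-type aerobic phenol oxidation, in which the cobalt–superoxo species abstracts the phenolic hydrogen and delivers oxygen to the free, activated para position, giving the para-quinone with water as the only co-product; no stereocenter.

**Step 2**
Reactants: 3 2'-hydroxy-3',4'-dimethoxyacetophenone
Product: 4 1-[2-(benzyloxy)-3,4-dimethoxyphenyl]ethanone
Conditions: BnBr, K2CO3, DMF, 60 °C
Reagents that add atoms: benzyl bromide, BrCc1ccccc1
Why: Williamson ether synthesis in warm DMF (which breaks the hydrogen bond to the ortho-acetyl group); the benzyl ether stops this phenol from intercepting the acyl azolium in step 5 or closing a dihydrobenzofuran later.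

**Step 3**
Reactants: 4 1-[2-(benzyloxy)-3,4-dimethoxyphenyl]ethanone
Product: 5 2-(benzyloxy)-3,4-dimethoxy-1-(prop-1-en-2-yl)benzene
Conditions: Ph3PCH3Br, KOtBu, THF, 0 °C to rt
Reagents that add atoms: methyltriphenylphosphonium bromide, C[P+](c1ccccc1)(c1ccccc1)c1ccccc1.[Br-]
Why: Wittig methylenation of an aryl methyl ketone that carries only one ortho substituent, using a non-stabilised ylide that tolerates the aryl ethers.

**Step 4**
Reactants: 5 2-(benzyloxy)-3,4-dimethoxy-1-(prop-1-en-2-yl)benzene
Product: 6 2-[2-(benzyloxy)-3,4-dimethoxyphenyl]prop-2-enal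
Conditions: SeO2 (1.5 equiv), 1,4-dioxane/H2O (20:1), 90 °C
Reagents that add atoms: selenium dioxide, O=[Se]=O
Why: Riley allylic oxidation (ene reaction, [2,3]-sigmatropic shift, then further oxidation of the allylic alcohol) at the only allylic C–H position, a standard entry to 2-arylacroleins from α-methylstyrenes; 6 is used at once because such enals dimerise on storage.

**Step 5 (key step)**
Reactants: 2 2,3-dimethoxy-1,4-benzoquinone; 6 2-[2-(benzyloxy)-3,4-dimethoxyphenyl]prop-2-enal (1.3 equiv)
Product: 8 (3S)-3-[2-(benzyloxy)-3,4-dimethoxyphenyl]-6-hydroxy-7,8-dimethoxychroman-2-one, via carbene-bound homoenolate 7 (not isolated)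
Conditions: N-mesityl cis-aminoindanol-derived triazolium chloride (15 mol %, enantiomer chosen for the 3S configuration of 8), NaOAc (20 mol %), 4 Å MS, degassed toluene/THF, 0 °C, Ar, 2 added by syringe pump over 6 h
Reagents that add atoms: none
Why: Proposed new method: the carbene adds to the aldehyde of 6 and a proton shift gives the extended Breslow intermediate 7, a homoenolate whose unhindered terminal CH2 (normally the electrophilic β-carbon of the enal) attacks the equally electrophilic, unsubstituted C5 of the C2-symmetric quinone 2 in a Michael addition, so only one regioisomer can form; aromatisation to the hydroquinone, then face-selective C-protonation of the α-aryl enol azolium (proton relayed through a six-membered array from the new ortho-phenol while the indane wall of the catalyst shields the other face) sets C3 as S, and the ortho-phenol then attacks the acyl azolium to close ring C and release the carbene; the closest known reaction types are the carbene-catalysed homoenolate [8+3] annulation of enals with tropone, homoenolate Michael additions to nitroalkenes and enones, the amine-catalysed α-arylation of aldehydes with quinones, and the carbene-catalysed enantioselective protonation of aryl-substituted azolium enolates; if the quinone instead oxidises 7, the resulting α,β-unsaturated acyl azolium and hydroquinone can still collapse to the same lactone by a Coates–Claisen-type [3+3] annulation.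

**Step 6**
Reactants: 8 (3S)-3-[2-(benzyloxy)-3,4-dimethoxyphenyl]-6-hydroxy-7,8-dimethoxychroman-2-one
Product: 10 (3S)-3-[2-(benzyloxy)-3,4-dimethoxyphenyl]-7,8-dimethoxychroman-6-ol, via lactol 9 (not isolated)
Conditions: DIBAL-H (2.3 equiv), CH2Cl2, −78 °C; then Et3SiH (6 equiv), BF3·OEt2 (5 equiv), −78 to −30 °C
Reagents that add atoms: none
Why: DIBAL-H reduction of a dihydrocoumarin stops at the tetrahedral aluminium lactolate at −78 °C (the first equivalent only deprotonates the phenol), and Lewis-acid ionisation to the cyclic oxocarbenium ion followed by silane hydride capture (ionic reduction of a lactol) gives the chroman, while the open α-aryl aldehyde is never liberated and the low temperature protects C3, which is not a reacting centre.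

**Step 7**
Reactants: 10 (3S)-3-[2-(benzyloxy)-3,4-dimethoxyphenyl]-7,8-dimethoxychroman-6-ol
Product: 11 (3S)-3-(2-hydroxy-3,4-dimethoxyphenyl)-7,8-dimethoxychroman-6-ol (target)
Conditions: H2 (1 atm), Pd/C (10 wt %), EtOAc/MeOH, rt
Reagents that add atoms: none
Why: Catalytic hydrogenolysis of the aryl benzyl ether; the chroman C–O bond is not benzylic, the aryl methyl ethers are inert and C3 is untouched, so the 3S configuration is carried into the target.

## Compound list

1 | 2,3-dimethoxyphenol | COc1cccc(O)c1OC | starting material
2 | 2,3-dimethoxy-1,4-benzoquinone | COC1=C(OC)C(=O)C=CC1=O | intermediate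
3 | 2'-hydroxy-3',4'-dimethoxyacetophenone | CC(=O)c1ccc(OC)c(OC)c1O | starting material
4 | 1-[2-(benzyloxy)-3,4-dimethoxyphenyl]ethanone | CC(=O)c1ccc(OC)c(OC)c1OCc1ccccc1 | intermediate
5 | 2-(benzyloxy)-3,4-dimethoxy-1-(prop-1-en-2-yl)benzene | C=C(C)c1ccc(OC)c(OC)c1OCc1ccccc1 | intermediate
6 | 2-[2-(benzyloxy)-3,4-dimethoxyphenyl]prop-2-enal | C=C(C=O)c1ccc(OC)c(OC)c1OCc1ccccc1 | intermediate
7 | extended Breslow intermediate (homoenolate): the cis-fused N-mesityl indeno-triazolo-oxazinylidene carbon joined through C=C(OH) to C(Ar)=CH2, Ar = 2-(benzyloxy)-3,4-dimethoxyphenyl (configuration of the catalyst not encoded in the SMILES) | Cc1cc(C)c(c(C)c1)N1N=C2COC3Cc4ccccc4C3N2C1=C(O)C(=C)c1ccc(OC)c(OC)c1OCc1ccccc1 | intermediate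
8 | (3S)-3-[2-(benzyloxy)-3,4-dimethoxyphenyl]-6-hydroxy-7,8-dimethoxychroman-2-one | COc1ccc([C@H]2C(=O)Oc3c(cc(O)c(OC)c3OC)C2)c(OCc4ccccc4)c1OC | intermediate
9 | (3S)-3-[2-(benzyloxy)-3,4-dimethoxyphenyl]-7,8-dimethoxychromane-2,6-diol (lactol, both C2 epimers; present in the flask as its diisobutylaluminium alkoxide) | COc1ccc([C@H]2C(O)Oc3c(cc(O)c(OC)c3OC)C2)c(OCc4ccccc4)c1OC | intermediate
10 | (3S)-3-[2-(benzyloxy)-3,4-dimethoxyphenyl]-7,8-dimethoxychroman-6-ol | COc1ccc([C@H]2COc3c(cc(O)c(OC)c3OC)C2)c(OCc4ccccc4)c1OC | intermediate
11 | (3S)-3-(2-hydroxy-3,4-dimethoxyphenyl)-7,8-dimethoxychroman-6-ol | COc1ccc([C@H]2COc3c(cc(O)c(OC)c3OC)C2)c(O)c1OC | target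

## Step count

Total step count: 7.
Longest linear sequence: 6 steps (3 → 4 → 5 → 6 → 8 → 10 → 11).

## Steps most likely to fail, with fallbacks

**Step 5 (highest risk).**
- The quinone may oxidise the Breslow intermediate or trap the carbene.
- α-Substituted enals engage carbenes slowly.
- The O-acylated hydroquinone 2-arylacrylate is the expected by-product.
- The acidic C3–H of 8 can lose ee under base.

The fallback sets out from 2 and 6 and comes back at 9. It uses normal polarity. Quinone 2 is reduced with aqueous Na2S2O4 to 2,3-dimethoxybenzene-1,4-diol F1. A chiral primary amine salt (9-amino-9-deoxy-epi-quinine or 9-amino-9-deoxy-epi-quinidine, whichever delivers (3S)-9, with trifluoroacetic acid) converts 6 into its iminium ion. F1 adds to the CH2 terminus through the ring carbon ortho to a hydroxyl (Friedel–Crafts-type conjugate addition). The resulting enamine is protonated enantioselectively, and the α-aryl aldehyde closes onto the neighbouring phenol to give lactol 9. This is treated with Et3SiH and BF3·OEt2 as in the second half of step 6.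

**Step 6.**
- Over-reduction of the aryl lactone is possible.
- Loss of C3–H from the oxocarbenium ion gives the enol ether, which would cause racemisation.
- The ortho-benzyloxy oxygen may participate.

The fallback sets out from 8 and comes back at 10, and avoids cations altogether. LiAlH4 in THF at −20 °C opens the lactone to 2-[(2S)-2-[2-(benzyloxy)-3,4-dimethoxyphenyl]-3-hydroxypropyl]-5,6-dimethoxybenzene-1,4-diol F2, handled under argon. A Mitsunobu cyclisation (PPh3 and DIAD premixed, THF, 0 °C) then closes the ortho-phenol onto the primary carbinol carbon. This is an SN2 displacement at CH2, so the stereocenter is not involved, and only this phenol can form a six-membered ring.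

**Step 4.**
- Yields may be moderate, selenium residues may persist, and enal 6 may polymerise at 90 °C.

The fallback sets out from 4 (bypassing 5) and comes back at 6. Corey–Chaykovsky methylenation (trimethylsulfonium iodide, NaH, DMSO/THF) gives 2-[2-(benzyloxy)-3,4-dimethoxyphenyl]-2-methyloxirane F3. Lithium diethylamide in THF isomerises the epoxide by β-elimination to 2-[2-(benzyloxy)-3,4-dimethoxyphenyl]prop-2-en-1-ol F4. MnO2 in CH2Cl2 at rt oxidises the allylic alcohol to 6 under mild conditions.

## Further compounds

F1 | step 5 | 2,3-dimethoxybenzene-1,4-diol | COc1c(O)ccc(O)c1OC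
F2 | step 6 | 2-[(2S)-2-[2-(benzyloxy)-3,4-dimethoxyphenyl]-3-hydroxypropyl]-5,6-dimethoxybenzene-1,4-diol | COc1ccc([C@@H](CO)Cc2cc(O)c(OC)c(OC)c2O)c(OCc3ccccc3)c1OC
F3 | step 4 | 2-[2-(benzyloxy)-3,4-dimethoxyphenyl]-2-methyloxirane (racemic) | CC1(CO1)c1ccc(OC)c(OC)c1OCc1ccccc1
F4 | step 4 | 2-[2-(benzyloxy)-3,4-dimethoxyphenyl]prop-2-en-1-ol | C=C(CO)c1ccc(OC)c(OC)c1OCc1ccccc1
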